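## Retrosynthetic overview

1. Target 28 ⇐ fluoride global deprotection of 27 ⇐ SeO2 allylic hydroxylation of the isopropenyl methyl ⇐ site-selective acylation of the C3 hydroxyl of diol 21 with the Roche-ester-derived acid 24.
2. Key disconnection C4–C5, which closes the cyclohexane: intramolecular indium Barbier reaction of bromo-enoate 19. The 2-(alkoxycarbonyl)allyl-indium is a homoenolate equivalent (acrylate β-carbon made nucleophilic) and attacks the lactol-masked C5 aldehyde, so two normally electrophilic carbons are joined.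
3. 19 ⇐ cross-metathesis of lactol 14 with 2-(trimethylsilyl)ethyl 2-(bromomethyl)acrylate 18; 14 ⇐ δ-lactone 13.
4. 13 ⇐ enantioselective Ireland–Claisen rearrangement of ester 9 (C6–C1 bond, quaternary C1 with its vinyl group), then desilylative lactonisation.
5. 9 ⇐ (R)-hex-1-en-5-yn-3-ol (asymmetric propargylation of acrolein) by Negishi carboalumination. Ring order: the temporary oxane (lactone, then lactol) first, the cyclohexane second (key step).

Atom labels used below: ring C1 (quaternary, methyl and vinyl), C2 (CH2), C3 (CH–O–acyl), C4 (CH–acrylate), C5 (CH–OH), C6 (CH–hydroxypropenyl).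

Assumption: the sense of induction of the chiral controllers in steps 1 and 5 is assigned by analogy with closely related substrates; if it proved opposite, the mirror-image controller would be used.

## Route

Step 1
Reactants: 1 acrolein; 2 allenylboronic acid pinacol ester
Product: 4 (3R)-hex-1-en-5-yn-3-ol, via pinacol borate 3 (not isolated)
Conditions: (R)-3,3′-bis(2,4,6-triisopropylphenyl)-1,1′-binaphthyl-2,2′-diyl hydrogenphosphate (5 mol %), 4 Å molecular sieves, toluene, −30 °C; aq. NaHCO3
Reagents that add atoms: none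
Why: Chiral phosphoric acid-catalysed asymmetric propargylation, in which the allenylboronate adds through a closed six-membered SE2′ transition state with the phosphate hydrogen-bonded to a boronate oxygen and shielding one aldehyde face, so the C3 carbinol centre is set as R.

Step 2
Reactants: 4 (3R)-hex-1-en-5-yn-3-ol
Product: 5 tert-butyl{[(3R)-hex-1-en-5-yn-3-yl]oxy}dimethylsilane
Conditions: TBSCl, imidazole, CH2Cl2, 0 °C → rt
Reagents that add atoms: tert-butyldimethylsilyl chloride, CC(C)(C)[Si](C)(C)Cl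
Why: Standard imidazole-promoted silylation of the secondary alcohol, which leaves the stereocentre untouched.

Step 3
Reactants: 5 silyl ether of (3R)-hex-1-en-5-yn-3-ol
Product: 7 (2E,5R)-5-{[tert-butyl(dimethyl)silyl]oxy}-3-methylhepta-2,6-dien-1-ol, via alkenylalane 6 (not isolated)
Conditions: Me3Al (2.5 equiv), Cp2ZrCl2 (0.25 equiv), CH2Cl2, 0 °C → rt; then (CH2O)n, THF, 0 °C → rt; aq. potassium sodium tartrate
Reagents that add atoms: trimethylaluminium, C[Al](C)C; formaldehyde (as paraformaldehyde), C=O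
Why: Negishi zirconium-catalysed carboalumination adds methyl and aluminium syn across the terminal alkyne with aluminium on the terminal carbon, and hydroxymethylation of alkenylalane 6 with retention fixes the E alkene (methyl cis to CH2OH) that the Claisen step needs.

Step 4
Reactants: 7 (2E,5R)-allylic alcohol; 8 3-methylbut-3-enoic acid
Product: 9 (2E,5R)-5-{[tert-butyl(dimethyl)silyl]oxy}-3-methylhepta-2,6-dien-1-yl 3-methylbut-3-enoate
Conditions: DCC, 4-(dimethylamino)pyridine (5 mol %), CH2Cl2, −10 → 0 °C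
Reagents that add atoms: none
Why: Steglich esterification of the primary allylic alcohol, run cold with little base so that the β,γ-unsaturated acid does not slide into conjugation.

Step 5
Reactants: 9 allylic 3-methylbut-3-enoate
Product: 13 (3S,4S,6R)-4,6-diethenyl-4-methyl-3-(prop-1-en-2-yl)oxan-2-one, via boron ketene acetal 10 (not isolated), via silyl ether acid 11 (not isolated), via hydroxy acid 12 (not isolated)
Conditions: (4R,5R)-2-bromo-1,3-bis{[3,5-bis(trifluoromethyl)phenyl]sulfonyl}-4,5-diphenyl-1,3,2-diazaborolidine (1.3 equiv), Et3N, toluene–hexane, −78 °C, then −20 → 4 °C, 10 d; aqueous work-up; then 48% aq. HF, MeCN, rt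
Reagents that add atoms: none
Why: Enantioselective Ireland–Claisen rearrangement through a chiral O-boryl ketene acetal: soft enolisation gives the ketene acetal with isopropenyl cis to the allyloxy oxygen, the chair transition state with the E-alkene methyl axial forms the C6–C1 bond and sets C6 (S) and quaternary C1 (S, vinyl formed directly) in the relative sense of the target while the sulfonamide controller chooses the face, and HF then removes the silyl ether so that the δ-hydroxy acid closes to the lactone.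

Step 6
Reactants: 13 δ-lactone
Product: 14 (3S,4S,6R)-4,6-diethenyl-4-methyl-3-(prop-1-en-2-yl)oxan-2-ol (both anomers)
Conditions: i-Bu2AlH (1.1 equiv), CH2Cl2, −78 °C; aq. potassium sodium tartrate
Reagents that add atoms: none
Why: Partial reduction of a lactone by i-Bu2AlH stops at the aluminium hemiacetal at −78 °C, giving a lactol that stores the epimerisable α-isopropenyl aldehyde (C5) and the C3 hydroxyl in masked form.

Step 7
Reactants: 15 2-(bromomethyl)acrylic acid; 16 2-(trimethylsilyl)ethanol
Product: 18 2-(trimethylsilyl)ethyl 2-(bromomethyl)prop-2-enoate, via acid chloride 17 (not isolated)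
Conditions: (COCl)2, N,N-dimethylformamide (cat.), CH2Cl2, 0 °C → rt; then 16, 2,6-lutidine, CH2Cl2, −20 → 0 °C
Reagents that add atoms: none
Why: Acid chloride formation and O-acylation with a hindered base that does not displace the allylic bromide.

Step 8
Reactants: 14 lactol; 18 2-(trimethylsilyl)ethyl 2-(bromomethyl)prop-2-enoate
Product: 19 2-(trimethylsilyl)ethyl (2Z)-2-(bromomethyl)-3-[(2R,4S,5S)-4-ethenyl-6-hydroxy-4-methyl-5-(prop-1-en-2-yl)oxan-2-yl]prop-2-enoate
Conditions: second-generation Hoveyda–Grubbs catalyst (10 mol %), 18 (4 equiv), 1,4-benzoquinone (20 mol %), CH2Cl2, 40 °C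
Reagents that add atoms: none
Why: Olefin cross-metathesis in which only the unhindered vinyl group on C3 engages (the vinyl on quaternary C1 and the isopropenyl group are too hindered), and the 1,1-disubstituted acrylate partner gives the thermodynamically preferred trisubstituted enoate with the ring carbon cis to CH2Br, as methacrylate-type partners do.

Step 9
Reactants: 19 lactol bromo-enoate
Product: 21 2-(trimethylsilyl)ethyl 2-[(1R,2S,3S,4S,6R)-4-ethenyl-2,6-dihydroxy-4-methyl-3-(prop-1-en-2-yl)cyclohexyl]prop-2-enoate, via allylindium species 20 (not isolated)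
Conditions: indium powder (2.5 equiv), THF–H2O 1:1, 0.01 M, rt
Reagents that add atoms: none
Why: Proposed new method: an intramolecular indium Barbier allylation on a lactol in water, in which the 2-(alkoxycarbonyl)allylindium 20 is a homoenolate equivalent (its nucleophilic γ-carbon C4 is the normally electrophilic β-carbon of the acrylate) that attacks the normally electrophilic aldehyde carbon C5 through a closed chair transition state fused to the chair of the forming cyclohexane, with the C6 isopropenyl equatorial, the C1 methyl axial and indium bridging the aldehyde oxygen and the free C3 hydroxyl held on the inside of the Z-allyl unit, which places O3 and O5 axial and the acrylate equatorial and so sets C4 and C5 all-cis to C3 and C6; the closest known reactions are indium-mediated additions of 2-(bromomethyl)acrylates to aldoses in water, chelation-controlled additions of γ-hydroxy 2-(bromomethyl)enoates, and zinc- or nickel-mediated cyclisations of 2-(bromomethyl)acrylates onto tethered aldehydes that give cis-fused products.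

Step 10
Reactants: 22 methyl (2S)-3-hydroxy-2-methylpropanoate
Product: 23 methyl (2S)-3-{[tert-butyl(dimethyl)silyl]oxy}-2-methylpropanoate
Conditions: TBSCl, imidazole, CH2Cl2, 0 °C → rt
Reagents that add atoms: tert-butyldimethylsilyl chloride, CC(C)(C)[Si](C)(C)Cl
Why: Silylation of the primary alcohol; the α-stereocentre is not involved.

Step 11
Reactants: 23 silylated Roche ester
Product: 24 (2S)-3-{[tert-butyl(dimethyl)silyl]oxy}-2-methylpropanoic acid
Conditions: LiOH, THF–H2O, 0 °C; then aq. HCl to pH 4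
Reagents that add atoms: lithium hydroxide, [Li+].[OH-]
Why: Saponification at 0 °C, mild enough to leave the α-methyl stereocentre and the primary silyl ether intact.

Step 12
Reactants: 21 cyclohexane diol; 24 (2S)-silyloxy acid
Product: 26 2-(trimethylsilyl)ethyl 2-[(1S,2S,3S,4S,6R)-6-{[(2S)-3-{[tert-butyl(dimethyl)silyl]oxy}-2-methylpropanoyl]oxy}-4-ethenyl-2-hydroxy-4-methyl-3-(prop-1-en-2-yl)cyclohexyl]prop-2-enoate, via mixed anhydride 25 (not isolated)
Conditions: 24, 2,4,6-trichlorobenzoyl chloride, Et3N, toluene, rt; then 21, 4-(dimethylamino)pyridine, toluene, 0 °C → rt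
Reagents that add atoms: none
Why: Yamaguchi esterification via mixed anhydride 25, in which the acyl group goes to the C3 hydroxyl (flanked by a CH2 group) in preference to the C5 hydroxyl (flanked by two branched carbons next to the quaternary centre), with the acid stereocentre carried over unchanged.

Step 13
Reactants: 26 C3 ester
Product: 27 2-(trimethylsilyl)ethyl 2-[(1S,2S,3R,4S,6R)-6-{[(2S)-3-{[tert-butyl(dimethyl)silyl]oxy}-2-methylpropanoyl]oxy}-4-ethenyl-2-hydroxy-3-(3-hydroxyprop-1-en-2-yl)-4-methylcyclohexyl]prop-2-enoate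
Conditions: SeO2 (0.5 equiv), t-BuOOH (2 equiv), CH2Cl2, 0 °C → rt, stopped at about 80% conversion
Reagents that add atoms: tert-butyl hydroperoxide, CC(C)(C)OO (terminal oxidant; the oxygen is delivered through selenium dioxide, O=[Se]=O)
Why: Selenium dioxide allylic oxidation (ene reaction, then 2,3-sigmatropic shift) at the methyl of the isopropenyl group, the only electron-rich alkene with accessible allylic hydrogens (the C1 vinyl has none, the acrylate is electron-poor, the ring methine next to the quaternary carbon is shielded), as is known for elemane-type isopropenyl groups.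

Step 14
Reactants: 27 fully protected precursor
Product: 28 2-[(1S,2S,3R,4S,6R)-4-ethenyl-2-hydroxy-6-{[(2S)-3-hydroxy-2-methylpropanoyl]oxy}-3-(3-hydroxyprop-1-en-2-yl)-4-methylcyclohexyl]prop-2-enoic acid
Conditions: tris(dimethylamino)sulfonium difluorotrimethylsilicate (4 equiv), N,N-dimethylformamide, 0 °C → rt; aq. NaH2PO4 (pH 5), no heating
Reagents that add atoms: none
Why: Fluoride-induced global deprotection, in which the 2-(trimethylsilyl)ethyl ester fragments to the carboxylate with loss of ethene and the primary silyl ether is cleaved under nearly neutral conditions, so that the cis γ-hydroxyl faces an unreactive carboxylate and no stereocentre is touched.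

## Compound list

1 | acrolein (prop-2-enal) | C=CC=O | starting material
2 | allenylboronic acid pinacol ester (4,4,5,5-tetramethyl-2-(propa-1,2-dien-1-yl)-1,3,2-dioxaborolane) | C=C=CB1OC(C)(C)C(C)(C)O1 | starting material
3 | 2-{[(3R)-hex-1-en-5-yn-3-yl]oxy}-4,4,5,5-tetramethyl-1,3,2-dioxaborolane | C#CC[C@@H](OB1OC(C)(C)C(C)(C)O1)C=C | intermediate
4 | (3R)-hex-1-en-5-yn-3-ol | C#CC[C@@H](O)C=C | intermediate
5 | tert-butyl{[(3R)-hex-1-en-5-yn-3-yl]oxy}dimethylsilane | C#CC[C@@H](O[Si](C)(C)C(C)(C)C)C=C | intermediate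
6 | [(1E,4R)-4-{[tert-butyl(dimethyl)silyl]oxy}-2-methylhexa-1,5-dien-1-yl]dimethylalumane | C[Al](C)/C=C(\C)C[C@@H](O[Si](C)(C)C(C)(C)C)C=C | intermediate
7 | (2E,5R)-5-{[tert-butyl(dimethyl)silyl]oxy}-3-methylhepta-2,6-dien-1-ol | OC/C=C(\C)C[C@@H](O[Si](C)(C)C(C)(C)C)C=C | intermediate
8 | 3-methylbut-3-enoic acid | C=C(C)CC(=O)O | starting material
9 | (2E,5R)-5-{[tert-butyl(dimethyl)silyl]oxy}-3-methylhepta-2,6-dien-1-yl 3-methylbut-3-enoate | C=C(C)CC(=O)OC/C=C(\C)C[C@@H](O[Si](C)(C)C(C)(C)C)C=C | intermediate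
10 | (4R,5R)-2-{[(1Z)-1-{[(2E,5R)-5-{[tert-butyl(dimethyl)silyl]oxy}-3-methylhepta-2,6-dien-1-yl]oxy}-3-methylbuta-1,3-dien-1-yl]oxy}-1,3-bis{[3,5-bis(trifluoromethyl)phenyl]sulfonyl}-4,5-diphenyl-1,3,2-diazaborolidine (isopropenyl cis to the allyloxy oxygen) | C=C(C)/C=C(\OC/C=C(\C)C[C@@H](O[Si](C)(C)C(C)(C)C)C=C)OB1N(S(=O)(=O)c2cc(cc(c2)C(F)(F)F)C(F)(F)F)[C@H](c2ccccc2)[C@@H](c2ccccc2)N1S(=O)(=O)c1cc(cc(c1)C(F)(F)F)C(F)(F)F | intermediate
11 | (2S,3S,5R)-5-{[tert-butyl(dimethyl)silyl]oxy}-3-ethenyl-3-methyl-2-(prop-1-en-2-yl)hept-6-enoic acid | C=C[C@](C)(C[C@@H](O[Si](C)(C)C(C)(C)C)C=C)[C@H](C(C)=C)C(=O)O | intermediate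
12 | (2S,3S,5R)-3-ethenyl-5-hydroxy-3-methyl-2-(prop-1-en-2-yl)hept-6-enoic acid | C=C[C@](C)(C[C@@H](O)C=C)[C@H](C(C)=C)C(=O)O | intermediate
13 | (3S,4S,6R)-4,6-diethenyl-4-methyl-3-(prop-1-en-2-yl)oxan-2-one | C=C[C@]1(C)C[C@H](C=C)OC(=O)[C@H]1C(C)=C | intermediate
14 | (3S,4S,6R)-4,6-diethenyl-4-methyl-3-(prop-1-en-2-yl)oxan-2-ol (both anomers) | C=C[C@]1(C)C[C@H](C=C)OC(O)[C@H]1C(C)=C | intermediate
15 | 2-(bromomethyl)acrylic acid | C=C(CBr)C(=O)O | starting material
16 | 2-(trimethylsilyl)ethanol | C[Si](C)(C)CCO | starting material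
17 | 2-(bromomethyl)prop-2-enoyl chloride | C=C(CBr)C(=O)Cl | intermediate
18 | 2-(trimethylsilyl)ethyl 2-(bromomethyl)prop-2-enoate | C=C(CBr)C(=O)OCC[Si](C)(C)C | intermediate
19 | 2-(trimethylsilyl)ethyl (2Z)-2-(bromomethyl)-3-[(2R,4S,5S)-4-ethenyl-6-hydroxy-4-methyl-5-(prop-1-en-2-yl)oxan-2-yl]prop-2-enoate (both anomers) | C=C[C@]1(C)C[C@H](/C=C(\CBr)C(=O)OCC[Si](C)(C)C)OC(O)[C@H]1C(C)=C | intermediate
20 | allylindium species of 19 in its open hydroxy-aldehyde form (drawn as the monovalent organoindium; ring carbon cis to CH2In) | O=C[C@@H](C(C)=C)[C@](C)(C=C)C[C@@H](O)/C=C(\C[In])C(=O)OCC[Si](C)(C)C | intermediate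
21 | 2-(trimethylsilyl)ethyl 2-[(1R,2S,3S,4S,6R)-4-ethenyl-2,6-dihydroxy-4-methyl-3-(prop-1-en-2-yl)cyclohexyl]prop-2-enoate | C=C[C@]1(C)C[C@@H](O)[C@@H](C(=C)C(=O)OCC[Si](C)(C)C)[C@@H](O)[C@H]1C(C)=C | intermediate
22 | methyl (2S)-3-hydroxy-2-methylpropanoate | COC(=O)[C@@H](C)CO | starting material
23 | methyl (2S)-3-{[tert-butyl(dimethyl)silyl]oxy}-2-methylpropanoate | COC(=O)[C@@H](C)CO[Si](C)(C)C(C)(C)C | intermediate
24 | (2S)-3-{[tert-butyl(dimethyl)silyl]oxy}-2-methylpropanoic acid | OC(=O)[C@@H](C)CO[Si](C)(C)C(C)(C)C | intermediate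
25 | (2S)-3-{[tert-butyl(dimethyl)silyl]oxy}-2-methylpropanoic 2,4,6-trichlorobenzoic anhydride | C[C@@H](CO[Si](C)(C)C(C)(C)C)C(=O)OC(=O)c1c(Cl)cc(Cl)cc1Cl | intermediate
26 | 2-(trimethylsilyl)ethyl 2-[(1S,2S,3S,4S,6R)-6-{[(2S)-3-{[tert-butyl(dimethyl)silyl]oxy}-2-methylpropanoyl]oxy}-4-ethenyl-2-hydroxy-4-methyl-3-(prop-1-en-2-yl)cyclohexyl]prop-2-enoate | C=C[C@]1(C)C[C@@H](OC(=O)[C@@H](C)CO[Si](C)(C)C(C)(C)C)[C@@H](C(=C)C(=O)OCC[Si](C)(C)C)[C@@H](O)[C@H]1C(C)=C | intermediate
27 | 2-(trimethylsilyl)ethyl 2-[(1S,2S,3R,4S,6R)-6-{[(2S)-3-{[tert-butyl(dimethyl)silyl]oxy}-2-methylpropanoyl]oxy}-4-ethenyl-2-hydroxy-3-(3-hydroxyprop-1-en-2-yl)-4-methylcyclohexyl]prop-2-enoate | C=C[C@]1(C)C[C@@H](OC(=O)[C@@H](C)CO[Si](C)(C)C(C)(C)C)[C@@H](C(=C)C(=O)OCC[Si](C)(C)C)[C@@H](O)[C@H]1C(=C)CO | intermediate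
28 | 2-[(1S,2S,3R,4S,6R)-4-ethenyl-2-hydroxy-6-{[(2S)-3-hydroxy-2-methylpropanoyl]oxy}-3-(3-hydroxyprop-1-en-2-yl)-4-methylcyclohexyl]prop-2-enoic acid (CNP0462645.3) | C=C[C@]1(C)C[C@@H](OC(=O)[C@@H](C)CO)[C@@H](C(=C)C(=O)O)[C@@H](O)[C@H]1C(=C)CO | target

## Step count and risks

Total: 14 steps (steps 7, 10 and 11 are side branches). Longest linear sequence: 11 steps (1–6, 8, 9, 12, 13, 14).

The three steps most likely to fail:

Step 9 (key cyclisation). The allylindium may be protonated or may eliminate the allylic oxygen before the lactol opens, or the ring may close to the wrong C4/C5 diastereomer. Fallback, setting out from 19 and coming back at 21: exchange bromide for acetate with CsOAc in N,N-dimethylformamide to give allylic acetate F1, then treat it with SmI2 in THF–MeOH at −78 °C. The polarity reversal is then moved to the aldehyde: its samarium ketyl at C5 adds 6-exo to the enoate β-carbon C4 in a chelated chair, and the resulting samarium enolate expels acetate to unveil the α-methylene ester of 21.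

Step 13 (allylic oxidation). Over-oxidation to the enal or attack at the ring methine would erode the yield. Fallback, setting out from 26 and coming back at 27: ene-type chlorination with NaOCl and CeCl3·7H2O in CH2Cl2–H2O at 0 °C (chloronium formation at the most electron-rich alkene, loss of a methyl proton) gives allylic chloride F2. Silver-assisted hydrolysis with Ag2O in aqueous acetone then gives 27; the 2-substituted allyl cation is symmetrical, so either terminus leads to the same alcohol.

Step 14 (global deprotection). A fluoride-generated C5 alkoxide could attack the still-intact ester to give the cis-fused lactone, or the acyl group could migrate from O3 to O5. Fallback, setting out from 26 and coming back at 28 without passing through 27: first silylate the C5 hydroxyl with triethylsilyl trifluoromethanesulfonate and 2,6-lutidine to give triethylsilyl ether F3, oxidise the isopropenyl methyl under the conditions of step 13 to give alcohol F4, then apply the fluoride conditions of step 14. The unhindered 2-(trimethylsilyl)ethyl ester fragments to the carboxylate before the hindered secondary silyl ether is cleaved, so no alkoxide ever sits next to an electrophilic ester.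

Further compounds

F1 | step 9 | 2-(trimethylsilyl)ethyl (2E)-2-[(acetyloxy)methyl]-3-[(2R,4S,5S)-4-ethenyl-6-hydroxy-4-methyl-5-(prop-1-en-2-yl)oxan-2-yl]prop-2-enoate | C=C[C@]1(C)C[C@H](/C=C(\COC(C)=O)C(=O)OCC[Si](C)(C)C)OC(O)[C@H]1C(C)=C
F2 | step 13 | 2-(trimethylsilyl)ethyl 2-[(1S,2S,3R,4S,6R)-6-{[(2S)-3-{[tert-butyl(dimethyl)silyl]oxy}-2-methylpropanoyl]oxy}-3-(3-chloroprop-1-en-2-yl)-4-ethenyl-2-hydroxy-4-methylcyclohexyl]prop-2-enoate | C=C[C@]1(C)C[C@@H](OC(=O)[C@@H](C)CO[Si](C)(C)C(C)(C)C)[C@@H](C(=C)C(=O)OCC[Si](C)(C)C)[C@@H](O)[C@H]1C(=C)CCl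
F3 | step 14 | 2-(trimethylsilyl)ethyl 2-[(1R,2S,3S,4S,6R)-6-{[(2S)-3-{[tert-butyl(dimethyl)silyl]oxy}-2-methylpropanoyl]oxy}-4-ethenyl-4-methyl-3-(prop-1-en-2-yl)-2-[(triethylsilyl)oxy]cyclohexyl]prop-2-enoate | C=C[C@]1(C)C[C@@H](OC(=O)[C@@H](C)CO[Si](C)(C)C(C)(C)C)[C@@H](C(=C)C(=O)OCC[Si](C)(C)C)[C@@H](O[Si](CC)(CC)CC)[C@H]1C(C)=C
F4 | step 14 | 2-(trimethylsilyl)ethyl 2-[(1R,2S,3R,4S,6R)-6-{[(2S)-3-{[tert-butyl(dimethyl)silyl]oxy}-2-methylpropanoyl]oxy}-4-ethenyl-3-(3-hydroxyprop-1-en-2-yl)-4-methyl-2-[(triethylsilyl)oxy]cyclohexyl]prop-2-enoate | C=C[C@]1(C)C[C@@H](OC(=O)[C@@H](C)CO[Si](C)(C)C(C)(C)C)[C@@H](C(=C)C(=O)OCC[Si](C)(C)C)[C@@H](O[Si](CC)(CC)CC)[C@H]1C(=C)CO
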